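Readings and results were computed for an exercise.

I decided to reckon the alder flask from its two ends and join them, since the question lies at 20 h, later than its last reading at 12.0 h.

| flask | substrate | partner | base | temperature | remark | time |
|---|---|---|---|---|---|---|
| alder | 0.016 M | 8 mM | 0.80 mM | 70 °C | the very flask that is asked about, followed so far |  |
| larch | 0.016 M | 5.4 mM | 0.80 mM | 65 °C | run made earlier |  |
| flask | 0.016 M | 8.00 mM | 0.800 mM | 70 °C |  | 20 h |

- alder (time / h: target / %): 0.667: 10; 2.00: 32; 3.00: 44; 5.00: 48; 8.00: 50; 10.0: 50; 12.0: 50
- larch (time / h: target / %): 0.167: 0; 0.417: 4; 0.833: 2; 1.33: 6; 1.50: 7; 2.00: 9; 3.00: 16

(each reading ± 1.5 percentage points)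

- additions bring no volume worth counting

- west: at 20 h add base, 100% of the amount charged, then wait 10 h
- north-east: change nothing and wait 10 h more
- north-west: at 20 h take out 90% of the released group then present, then wait 10 h
- south-east: at 20 h add partner, 100% of the amount charged, then wait 10 h
- east: at 20 h raise the temperature by 10 K, then wait 10 h

* target, in percent of the substrate first charged, at 20 h
* the remedy with the largest gain of target, or "none" below 2 percentage points (west / north-east / north-west / south-east / east / none)
* target present, in percent of the substrate first charged, after north-east
* target present, in percent of the substrate first charged, after north-west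

The charges give 50.0% for the partner roof, the share of the charged substrate that the charged partner can turn into target when one partner serves one substrate. With less partner charged than substrate, that makes partner the limiting reagent.

In the first instants the alder target climbed, 10% at 0.667 h and 32% at 2.00 h, and by my estimate that pace, counted from the start and held straight on, reaches the roof after 3.03 h. In the middle, at 3.00 h, the alder reading of 44% meant, one partner to one substrate, that about 12.0% of the partner charge remained against 56.0% of the substrate charge, so partner was about to matter. At the end the alder readings stood at 50%, 50% and 50%, level with the roof within a scatter of 1.5 percentage points. The two ends join: the bend in the alder readings came between 3.00 h and 8.00 h, and 20 h lies well beyond it.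

The larch run says little here, because its roof of 33.8% stood above its last reading of 16%.

So I committed to 50.0% at 20 h, the same after waiting or after taking out released group. I chose south-east, whose dose lifts the roof to 100%, while west and east leave the charges of partner and substrate as they were.

The forecast gave 50% (48.5% to 51.5%), south-east as the remedy, 50% (48.5% to 51.5%) after north-east and 50% (48% to 56%) after north-west. Its ground: “Only fresh partner restarts the reaction, so south-east is best.”

The alder flask gave 50.0% at 20 h, 50.0% after north-east and 50.0% after north-west, and south-east gained 45 points.

    substrate + partner + released group → target + 2 released group (k = 260 L² mol⁻² min⁻¹, Ea = 55.0 kJ mol⁻¹)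
    substrate + partner → target + released group (k = 0.250 L mol⁻¹ min⁻¹, Ea = 85.0 kJ mol⁻¹)
    crystals ⇌ released group, rate k3*(cs3 - [released group]) while solid is left; crystals form when [released group] > cs3 (solubility = 6.20 mM, k = 0.160 min⁻¹)
    base + released group ⇌ salt, settled at all times (K = 1.20 × 10⁶ L mol⁻¹, ΔH = −41.0 kJ mol⁻¹)
    (constants at 70 °C)

At 20.0 h the alder target stood at the roof of 50.0%, with partner at 0% of its charge and substrate at 50.0%. The neighbour flask with less partner held 0.300 equiv of it, so its roof was 30.0%. It gave 30.0%, with 0% of its partner and 70% of its substrate left.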